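The cyclopentane (ring atoms C1–C5: C1 aryl-bearing quaternary carbon, C2 the CHMe carbon, C3 the bromomethylidene carbon, C4/C5 methylenes) is cut at C1–C2 and C3–C4. One operation makes both bonds from an acyclic (Z)-allyl (E)-propenyl ether in which oxygen temporarily links C3 to C4: Claisen rearrangement forms C1–C2 and both stereocentres, then rhodium-catalysed hydroacylation of the unveiled aldehyde closes C3–C4. The step exploits the 1,2-disposition of C1/C2 next to a C3 carbonyl (later the alkylidene) and the ortho phenol, which lets a coumarin lactone lock the Z alkene. A ketoreductase resolution sets absolute configuration; boron-Wittig olefination and bromodeboronation with inversion give the Z vinyl bromide.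

Key step: step 5

Remark: the thermal rearrangement is not enantioselective, so material is racemic through step 5 and the absolute configuration is fixed by the enzymatic kinetic resolution in step 6.

Step 1
Reactants: 1 4,7-dimethylcoumarin
Product: 2 (Z)-2-(4-hydroxybut-2-en-2-yl)-5-methylphenol
Conditions: i-Bu2AlH (3 equiv), CH2Cl2, −78 to 0 °C; aq. potassium sodium tartrate work-up
Reagents that add atoms: none
Why: Hydride reduction of the unsaturated lactone to the allylic diol should proceed by 1,2-addition only and keep the ring-enforced Z geometry, with the aryl group cis to the CH2OH arm.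

Step 2
Reactants: 2 (Z)-2-(4-hydroxybut-2-en-2-yl)-5-methylphenol
Product: 3 (Z)-3-[2-(methoxymethoxy)-4-methylphenyl]but-2-en-1-ol
Conditions: MOMCl (1.1 equiv), K2CO3, acetone, 0 °C to rt
Reagents that add atoms: chloromethyl methyl ether (MOMCl), COCCl
Why: Williamson-type O-alkylation should occur only at the phenoxide, because carbonate does not deprotonate the primary alcohol, and masking the phenol blocks closure to the 2H-chromene.

Step 3
Reactants: 3 (Z)-3-[2-(methoxymethoxy)-4-methylphenyl]but-2-en-1-ol
Product: 4 1-[(2Z)-4-(allyloxy)but-2-en-2-yl]-2-(methoxymethoxy)-4-methylbenzene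
Conditions: NaH, allyl bromide, Bu4NI (cat.), THF, 0 °C to rt
Reagents that add atoms: allyl bromide, C=CCBr
Why: Williamson ether synthesis on the primary allylic alkoxide installs the three carbons that become C3, C2 and the C2 methyl group.

Step 4
Reactants: 4 1-[(2Z)-4-(allyloxy)but-2-en-2-yl]-2-(methoxymethoxy)-4-methylbenzene
Product: 5 2-(methoxymethoxy)-4-methyl-1-[(2Z)-4-{[(1E)-prop-1-en-1-yl]oxy}but-2-en-2-yl]benzene
Conditions: [Ir(cod)(PMePh2)2]PF6 (2 mol %, activated with H2), THF, rt
Reagents that add atoms: none
Why: Iridium-hydride-catalysed allyl-to-propenyl ether isomerisation should act only on the monosubstituted allyl group and give the (E)-enol ether, leaving the trisubstituted Z alkene untouched.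

Step 5
Reactants: 5 2-(methoxymethoxy)-4-methyl-1-[(2Z)-4-{[(1E)-prop-1-en-1-yl]oxy}but-2-en-2-yl]benzene
Product: 7 rac-(2R,3R)-3-[2-(methoxymethoxy)-4-methylphenyl]-2,3-dimethylcyclopentan-1-one, via pentenal 6 (not isolated)
Conditions: [Rh(cod)Cl]2 (2.5 mol %), dppe (5.5 mol %), PhCN, 150 °C, sealed tube, Ar
Reagents that add atoms: none
Why: Heating triggers a concerted [3,3]-sigmatropic (Claisen) rearrangement that breaks the C4–O bond and forms C1–C2 to give pentenal 6; the monovalent rhodium catalyst then inserts into the aldehyde C–H bond, adds Rh–H across the terminal vinyl group and reductively eliminates from a six-membered acyl-alkyl rhodacycle to form C3–C4. The closest known reaction type is the rhodium-catalysed tandem Claisen rearrangement–intramolecular hydroacylation of allyl vinyl ethers to cyclopentanones. The five-membered ring closes by a formally 5-endo-trig acylation of the vinyl group, which the metallacycle pathway makes possible. C1 and C2 are both set in the chair-like [3,3] transition state by the two alkene geometries: the Z allyl unit (aryl pseudoaxial, methyl pseudoequatorial) and the E enol ether (methyl pseudoequatorial) should place the aryl group and the C2 methyl cis, and the product is racemic. The step needs chair over boat selectivity, no epimerisation at C2 and no decarbonylation; the geometrically pure enol ether, the neutral catalyst and the fast cyclisation of a gem-disubstituted pentenal with an unsubstituted vinyl group are expected to secure this.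

Step 6
Reactants: 7 rac-(2R,3R)-3-[2-(methoxymethoxy)-4-methylphenyl]-2,3-dimethylcyclopentan-1-one
Product: 8 (2R,3R)-3-[2-(methoxymethoxy)-4-methylphenyl]-2,3-dimethylcyclopentan-1-one
Conditions: ketoreductase (NADPH-dependent alcohol dehydrogenase, panel-selected), NADP+ (cat.), i-PrOH, potassium phosphate buffer pH 7, DMSO (5% v/v), 30 °C, stopped just past half conversion
Reagents that add atoms: none
Why: Enzymatic kinetic resolution by a ketoreductase should reduce only the (2S,3S)-ketone to the cyclopentanol, so the unreduced (2R,3R)-enantiomer is recovered and both stereocentres are fixed in absolute terms.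

Step 7
Reactants: 8 (2R,3R)-3-[2-(methoxymethoxy)-4-methylphenyl]-2,3-dimethylcyclopentan-1-one
Product: 9 (2R,3R)-3-[5-bromo-2-(methoxymethoxy)-4-methylphenyl]-2,3-dimethylcyclopentan-1-one
Conditions: NBS (1.05 equiv), MeCN, 0 °C to rt, dark
Reagents that add atoms: N-bromosuccinimide (NBS), O=C1CCC(=O)N1Br
Why: Electrophilic aromatic bromination of the alkoxyarene should go para to the OMOM group and ortho to the ring methyl, the most activated and least hindered position.

Step 8
Reactants: 9 (2R,3R)-3-[5-bromo-2-(methoxymethoxy)-4-methylphenyl]-2,3-dimethylcyclopentan-1-one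
Product: 11 2-{(E)-[(2S,3R)-3-[5-bromo-2-(methoxymethoxy)-4-methylphenyl]-2,3-dimethylcyclopentylidene]methyl}-4,4,5,5-tetramethyl-1,3,2-dioxaborolane, via lithium alkoxide 10 (not isolated)
Conditions: CH2(Bpin)2 (1.3 equiv), lithium 2,2,6,6-tetramethylpiperidide (1.2 equiv), THF, 0 °C; then 9, −78 °C to rt
Reagents that add atoms: bis[(pinacolato)boryl]methane, C(B1OC(C)(C)C(C)(C)O1)B1OC(C)(C)C(C)(C)O1
Why: In this boron-Wittig olefination the α-boryl carbanion adds to the ketone and syn B–O elimination should leave the remaining Bpin trans to the bulkier C2 side (cis to the C4 methylene), while the weakly basic reagent should spare the epimerisable C2; the 2S label reflects a change in CIP priorities, not inversion.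

Step 9
Reactants: 11 2-{(E)-[(2S,3R)-3-[5-bromo-2-(methoxymethoxy)-4-methylphenyl]-2,3-dimethylcyclopentylidene]methyl}-4,4,5,5-tetramethyl-1,3,2-dioxaborolane
Product: 13 1-bromo-5-[(1R,2R,3Z)-3-(bromomethylidene)-1,2-dimethylcyclopentyl]-4-(methoxymethoxy)-2-methylbenzene, via dibromide 12 (not isolated)
Conditions: Br2 (1.05 equiv), CH2Cl2, −78 °C; then NaOMe, MeOH, −78 to 0 °C
Reagents that add atoms: bromine, BrBr
Why: Bromodeboronation with inversion, by anti addition of Br2 and then methoxide-induced anti elimination of boron and bromide, should move the halogen to the side that was trans to boron, that is cis to C2, giving the Z bromomethylidene.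

Step 10
Reactants: 13 1-bromo-5-[(1R,2R,3Z)-3-(bromomethylidene)-1,2-dimethylcyclopentyl]-4-(methoxymethoxy)-2-methylbenzene
Product: 14 4-bromo-2-[(1R,2R,3Z)-3-(bromomethylidene)-1,2-dimethylcyclopentyl]-5-methylphenol
Conditions: HCl (3 M aq.), MeOH, 45 °C
Reagents that add atoms: none
Why: Acid-catalysed acetal cleavage (MOM removal) should free the phenol without touching the vinyl bromide, the aryl bromide or either stereocentre.

Compound list
1 | 4,7-dimethylcoumarin (4,7-dimethyl-2H-chromen-2-one) | Cc1ccc2c(C)cc(=O)oc2c1 | starting material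
2 | (Z)-2-(4-hydroxybut-2-en-2-yl)-5-methylphenol (aryl cis to CH2OH) | Cc1ccc(/C(C)=C\CO)c(O)c1 | intermediate
3 | (Z)-3-[2-(methoxymethoxy)-4-methylphenyl]but-2-en-1-ol | COCOc1cc(C)ccc1/C(C)=C\CO | intermediate
4 | 1-[(2Z)-4-(allyloxy)but-2-en-2-yl]-2-(methoxymethoxy)-4-methylbenzene | COCOc1cc(C)ccc1/C(C)=C\COCC=C | intermediate
5 | 2-(methoxymethoxy)-4-methyl-1-[(2Z)-4-{[(1E)-prop-1-en-1-yl]oxy}but-2-en-2-yl]benzene | COCOc1cc(C)ccc1/C(C)=C\CO/C=C/C | intermediate
6 | rac-(2R,3R)-3-[2-(methoxymethoxy)-4-methylphenyl]-2,3-dimethylpent-4-enal (racemate, one enantiomer drawn; not isolated) | Cc1ccc(c(OCOC)c1)[C@](C)(C=C)[C@@H](C)C=O | intermediate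
7 | rac-(2R,3R)-3-[2-(methoxymethoxy)-4-methylphenyl]-2,3-dimethylcyclopentan-1-one (racemate, one enantiomer drawn; aryl cis to the C2 methyl) | Cc1ccc(c(OCOC)c1)[C@]1(C)CCC(=O)[C@@H]1C | intermediate
8 | (2R,3R)-3-[2-(methoxymethoxy)-4-methylphenyl]-2,3-dimethylcyclopentan-1-one (single enantiomer) | Cc1ccc(c(OCOC)c1)[C@]1(C)CCC(=O)[C@@H]1C | intermediate
9 | (2R,3R)-3-[5-bromo-2-(methoxymethoxy)-4-methylphenyl]-2,3-dimethylcyclopentan-1-one | Cc1cc(OCOC)c(cc1Br)[C@]1(C)CCC(=O)[C@@H]1C | intermediate
10 | lithium alkoxide from addition of [bis(pinacolatoboryl)methyl]lithium to the carbonyl of 9, new C–C bond on the face anti to the aryl group (not isolated) | Cc1cc(OCOC)c(cc1Br)[C@]1(C)CC[C@@]([O-])(C(B2OC(C)(C)C(C)(C)O2)B2OC(C)(C)C(C)(C)O2)[C@@H]1C.[Li+] | intermediate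
11 | 2-{(E)-[(2S,3R)-3-[5-bromo-2-(methoxymethoxy)-4-methylphenyl]-2,3-dimethylcyclopentylidene]methyl}-4,4,5,5-tetramethyl-1,3,2-dioxaborolane (boron cis to the ring CH2) | Cc1cc(OCOC)c(cc1Br)[C@]1(C)CC/C(=C\B2OC(C)(C)C(C)(C)O2)[C@@H]1C | intermediate
12 | vicinal dibromide from anti addition of Br2 across the exocyclic alkene of 11 (one of two anti adducts, which converge; not isolated) | Cc1cc(OCOC)c(cc1Br)[C@]1(C)CC[C@@](Br)([C@H](Br)B2OC(C)(C)C(C)(C)O2)[C@@H]1C | intermediate
13 | 1-bromo-5-[(1R,2R,3Z)-3-(bromomethylidene)-1,2-dimethylcyclopentyl]-4-(methoxymethoxy)-2-methylbenzene | Cc1cc(OCOC)c(cc1Br)[C@]1(C)CC/C(=C/Br)[C@@H]1C | intermediate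
14 | 4-bromo-2-[(1R,2R,3Z)-3-(bromomethylidene)-1,2-dimethylcyclopentyl]-5-methylphenol | Cc1cc(O)c([C@]2(C)CC/C(=C/Br)[C@@H]2C)cc1Br | target

Total step count: 10. Longest linear sequence: 10 steps (1 to 14).

Steps most likely to fail

Step 5. The aldehyde may lose CO on rhodium at 150 °C, the rearrangement may leak through a boat-like transition state, or C2 may epimerise before ring closure. Fallback: it sets out from 5 and comes back at 7. Heating 5 without metal (xylene, 140 °C) should give aldehyde 6, here isolated. Propane-1,3-dithiol with Zn(OTf)2 (cat.) would convert it into the dithioacetal F1. Hydroboration with 9-BBN and oxidation with NaBO3 would give the primary alcohol F2, and TsCl in pyridine the tosylate F3. Deprotonation with n-BuLi (THF, −30 °C) should close the ring by Corey–Seebach alkylation to the spiro dithioketal F4. MeI and CaCO3 in aqueous MeCN would then unmask the ketone and return 7.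

Step 8. The hindered, enolisable ketone may be deprotonated instead of attacked, which would also scramble C2, and the B–O elimination may give poor control of alkene geometry. Fallback: it sets out from 9 and comes back at 13, passing by 11 and 12. Ramirez dibromo-olefination (CBr4, PPh3, toluene, 100 °C) under non-basic conditions should give the dibromomethylidene compound F5. Hydrogenolysis with Bu3SnH and Pd(PPh3)4, a zerovalent palladium catalyst, should then remove the less hindered bromine, the one cis to the ring CH2, and leave the Z vinyl bromide 13.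

Step 6. The enzyme may fail to tell the enantiomers apart, or the lipophilic substrate may be taken up too slowly. Fallback: it sets out from 7 and comes back at 8. Preparative chromatography of racemic 7 on a chiral stationary phase (amylose tris(3,5-dimethylphenylcarbamate), supercritical CO2/MeOH) would deliver the (2R,3R)-enantiomer 8 directly.

Further compounds
F1 | step 5 | rac-1,3-dithiane of aldehyde 6: 2-[3-[2-(methoxymethoxy)-4-methylphenyl]-3-methylpent-4-en-2-yl]-1,3-dithiane, same relative configuration as 6 | Cc1ccc(c(OCOC)c1)[C@](C)(C=C)[C@@H](C)C1SCCCS1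
F2 | step 5 | rac-primary alcohol from anti-Markovnikov hydration of the vinyl group of F1: 4-(1,3-dithian-2-yl)-3-[2-(methoxymethoxy)-4-methylphenyl]-3-methylpentan-1-ol | Cc1ccc(c(OCOC)c1)[C@](C)(CCO)[C@@H](C)C1SCCCS1
F3 | step 5 | rac-4-methylbenzenesulfonate (tosylate) of F2 | Cc1ccc(c(OCOC)c1)[C@](C)(CCOS(=O)(=O)c1ccc(C)cc1)[C@@H](C)C1SCCCS1
F4 | step 5 | rac-spiro dithioketal of ketone 7: 2-[2-(methoxymethoxy)-4-methylphenyl]-1,2-dimethyl-6,10-dithiaspiro[4.5]decane | Cc1ccc(c(OCOC)c1)[C@]1(C)CCC2(SCCCS2)[C@@H]1C
F0 | step 6 | none | none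
F5 | step 8 | 1-bromo-5-[(1R,2R)-3-(dibromomethylidene)-1,2-dimethylcyclopentyl]-4-(methoxymethoxy)-2-methylbenzene | Cc1cc(OCOC)c(cc1Br)[C@]1(C)CCC(=C(Br)Br)[C@@H]1C
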